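**Strategy.** The route rests on disconnecting the bond between side-chain C1' and ring C2, the fully substituted carbon flanked by ring oxygen O1 and the C3 carbonyl of the oxan-3-one. This O1–C2–C3=O unit is read as a tertiary 2-furyl carbinol (Achmatowicz retron). Both carbons are donors, so they are joined with polarity reversal: the lithiated (S)-1-(5-methylfuran-2-yl)ethyl carbamate captures the primary alkyl pinacol boronate that carries the whole arylated C10 side chain, and a stereospecific 1,2-metalate shift forges C1'–C2 and sets C2. The furan then becomes the pyranone by oxidative ring expansion, C6 methylation and catalyst-controlled C5 hydroxylation.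

Key step: step 11

**Remarks on the chemistry**
- Ar = 2-methoxy-3-methyl-5-(triisopropylsilyloxy)phenyl. Ring atoms are O1 and C2–C6 of the oxan-3-one; side-chain carbons are C1'–C10', counted from C2.
- The side-chain carbinol C6' is made racemic in step 4 and carried as an epimer mixture, because step 17 oxidises it to the ketone; its centre is left undefined in the SMILES.
- C6 of 25 and 26 is an epimer mixture that step 14 makes non-stereogenic.
- But-2-ynal is taken as commercial (otherwise MnO2 oxidation of but-2-yn-1-ol).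
- In step 15 the ligand antipode that delivers boron to the Si face of C5 is to be fixed on a model enone.

**Route**

Step 1
Reactants: 1 4-methoxy-3-methylphenol
Product: 2 triisopropyl(4-methoxy-3-methylphenoxy)silane
Conditions: TIPSCl, imidazole, DMF, rt
Reagents that add atoms: triisopropylsilyl chloride, CC(C)[Si](Cl)(C(C)C)C(C)C
Why: Imidazole-promoted silylation masks the phenol as a bulky, base-stable, poorly coordinating aryl silyl ether that should survive the organolithium, aluminium and basic peroxide steps and fall to fluoride at the end.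

Step 2
Reactants: 2 triisopropyl(4-methoxy-3-methylphenoxy)silane
Product: 4 [2-methoxy-3-methyl-5-(triisopropylsilyloxy)phenyl]methanol (Ar–CH2OH), via aryllithium 3 (not isolated)
Conditions: n-BuLi, TMEDA, Et2O, 0 °C to rt; then paraformaldehyde, −78 °C to rt
Reagents that add atoms: formaldehyde (from paraformaldehyde), C=O
Why: Directed ortho-metalation should occur only ortho to methoxy (its other ortho position carries the methyl, and the bulky silyloxy group shields its own ortho positions), and the aryllithium is trapped by formaldehyde.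

Step 3
Reactants: 4 Ar–CH2OH
Product: 5 2-methoxy-3-methyl-5-(triisopropylsilyloxy)benzyl chloride (Ar–CH2Cl)
Conditions: PPh3, NCS, CH2Cl2, 0 °C
Reagents that add atoms: N-chlorosuccinimide, O=C1CCC(=O)N1Cl
Why: Appel-type chlorination via the alkoxyphosphonium salt converts the electron-rich benzylic alcohol to the chloride under neutral conditions that spare the aryl silyl ether.

Step 4
Reactants: 6 but-2-ynal; 7 3-bromoprop-1-yne
Product: 9 rac-hepta-1,5-diyn-4-ol, via allenylzinc bromide 8 (not isolated)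
Conditions: Zn dust, THF/sat. aq NH4Cl, 0 °C
Reagents that add atoms: none
Why: Barbier propargylation, in which allenylzinc bromide adds to the aldehyde through an SE2' transition state to give the homopropargylic alcohol; the new carbinol centre (later C6') is deliberately racemic.

Step 5
Reactants: 9 rac-hepta-1,5-diyn-4-ol; 5 Ar–CH2Cl
Product: 11 (6E)-8-Ar-6-methyloct-6-en-2-yn-4-ol, via alkenylalane 10 (not isolated)
Conditions: AlMe3 (3.5 equiv), Cp2ZrCl2 (0.3 equiv), CH2Cl2, 0 °C to rt; volatiles removed; then 5, Pd(PPh3)4 (5 mol %), THF, rt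
Reagents that add atoms: trimethylaluminium, C[Al](C)C
Why: Zirconium-catalysed syn methylalumination (Negishi carboalumination) is selective for the terminal alkyne and gives the (E)-2-methylalkenylalane, which is cross-coupled with the benzylic chloride under palladium catalysis with retention, so the C8'=C9' (E) geometry follows from the syn addition.

Step 6
Reactants: 11 (6E)-8-Ar-6-methyloct-6-en-2-yn-4-ol
Product: 13 (2Z,6E)-8-Ar-2-iodo-6-methylocta-2,6-dien-4-ol, via cyclic alkenylalanate 12 (not isolated)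
Conditions: NaAlH2(OCH2CH2OCH3)2, THF, 0 °C to rt; then I2, THF, −78 °C
Reagents that add atoms: iodine, II
Why: Hydroxyl-directed trans-hydroalumination of the propargylic alcohol places aluminium on the distal alkyne carbon cis to the carbinol in a five-membered alanate, and iodinolysis with retention gives the (Z)-γ-iodo allylic alcohol, which fixes the later C4'=C5' geometry.

Step 7
Reactants: 13 (2Z,6E)-8-Ar-2-iodo-6-methylocta-2,6-dien-4-ol
Product: 14 [(2Z,6E)-8-Ar-2-iodo-6-methylocta-2,6-dien-4-yl]oxy(triethyl)silane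
Conditions: TESCl, imidazole, DMF, 0 °C
Reagents that add atoms: chlorotriethylsilane, CC[Si](Cl)(CC)CC
Why: Silylation protects C6'–OH as a triethylsilyl ether that tolerates carbanions and aqueous base but can later be removed by mild acid in the presence of the aryl triisopropylsilyl ether.

Step 8
Reactants: 14 vinyl iodide; 15 allylboronic acid pinacol ester
Product: 17 2-[(4Z,8E)-10-Ar-4,8-dimethyl-6-(triethylsilyloxy)deca-4,8-dien-1-yl]-4,4,5,5-tetramethyl-1,3,2-dioxaborolane, via borane 16 (not isolated)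
Conditions: 15, 9-BBN, THF, rt; then 14, Pd(dppf)Cl2 (5 mol %), AsPh3, aq K3PO4, THF/DMF, rt
Reagents that add atoms: none
Why: B-alkyl Suzuki–Miyaura coupling, in which 9-BBN hydroborates the allyl boronate at the terminal carbon and only the trialkylborane transmetalates under aqueous base, so the (Z)-vinyl iodide is alkylated with retention while the pinacol boronate survives as the handle for the key step.

Step 9
Reactants: 18 1-(5-methylfuran-2-yl)ethanone
Product: 19 (S)-1-(5-methylfuran-2-yl)ethanol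
Conditions: RuCl[(S,S)-TsDPEN](p-cymene) (1 mol %), HCO2H/Et3N (5:2), rt
Reagents that add atoms: none
Why: Noyori asymmetric transfer hydrogenation, in which the (S,S)-diamine ruthenium hydride should deliver hydride to the Re face of the heteroaryl methyl ketone as it does for aryl methyl ketones, giving the (S)-carbinol.

Step 10
Reactants: 19 (S)-1-(5-methylfuran-2-yl)ethanol
Product: 20 (S)-1-(5-methylfuran-2-yl)ethyl N,N-diisopropylcarbamate
Conditions: iPr2NCOCl, Et3N, DMAP (cat.), toluene, 80 °C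
Reagents that add atoms: N,N-diisopropylcarbamoyl chloride, CC(C)N(C(C)C)C(Cl)=O
Why: Carbamoylation installs the group that both directs and stabilises α-lithiation and later serves as the leaving group of the 1,2-shift, without touching the stereocentre.

Step 11
Reactants: 20 (S)-carbamate; 17 side-chain pinacol boronate
Product: 24 (2R,6Z,10E)-12-Ar-6,10-dimethyl-2-(5-methylfuran-2-yl)-8-(triethylsilyloxy)dodeca-6,10-dien-2-ol, via lithiated carbamate 21 (not isolated), via boronate complex 22 (not isolated), via tertiary boronic ester 23 (not isolated)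
Conditions: 20 (1.5 equiv), s-BuLi (1.4 equiv), Et2O, −78 °C; add 17, −78 °C to rt; then 2 M NaOH, 30% H2O2, THF, 0 °C to rt
Reagents that add atoms: hydrogen peroxide, OO
Why: s-BuLi removes the carbinol hydrogen of 20 (acidified by the furan and the coordinating carbamate) with retention, the lithium carbenoid 21 adds to boron of 17 with retention to give ate complex 22, on warming the primary alkyl group migrates from boron to carbon anti to the departing carbamate (inversion) to give 23, and oxidation of C–B proceeds with retention. The closest known reaction type is the lithiation–borylation of secondary benzylic carbamates (a Matteson-type 1,2-metalate rearrangement), here with 2-furyl as the aryl group. No ring is closed in this step. The new stereocentre C2 is controlled only by the configuration of (S)-20 through the retention, retention, inversion, retention sequence, which should give the (R)-tertiary alcohol. The step needs α-lithiation instead of ring lithiation (furan C5 is blocked by methyl and the carbamate directs to the α position), exclusive migration of the alkyl group (the pinacol oxygens do not migrate) and configurational stability of 21 (kept at −78 °C in Et2O); the silyl ethers and alkenes of 17 are inert to the hindered carbanion. Both carbons are donors (C–Li and C–B), and the union works because C2 turns into a carbenoid electrophile inside the ate complex.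

Step 12
Reactants: 24 tertiary furyl carbinol
Product: 25 (2R)-2-[(4Z,8E)-10-Ar-4,8-dimethyl-6-(triethylsilyloxy)deca-4,8-dien-1-yl]-6-hydroxy-2,6-dimethyl-2H-pyran-3(6H)-one
Conditions: VO(acac)2 (5 mol %), t-BuOOH (decane), CH2Cl2, 0 °C to rt
Reagents that add atoms: tert-butyl hydroperoxide, CC(C)(C)OO
Why: Achmatowicz rearrangement, in which hydroxyl-directed vanadium-catalysed oxidation touches only the furan and the resulting (Z)-enedione closes through the C2 oxygen onto the C6 ketone to the six-membered hemiketal, leaving C2 unchanged and the remote alkenes and arene untouched.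

Step 13
Reactants: 25 hemiketal
Product: 26 (2R)-6-acetoxy-2-[(4Z,8E)-10-Ar-4,8-dimethyl-6-(triethylsilyloxy)deca-4,8-dien-1-yl]-2,6-dimethyl-2H-pyran-3(6H)-one
Conditions: Ac2O, Et3N, DMAP (cat.), CH2Cl2, 0 °C
Reagents that add atoms: acetic anhydride, CC(=O)OC(C)=O
Why: DMAP-catalysed acylation locks the ring form of the hemiketal and turns the C6 hydroxyl into a leaving group.

Step 14
Reactants: 26 ketal acetate
Product: 27 (2R)-2-[(4Z,8E)-10-Ar-4,8-dimethyl-6-(triethylsilyloxy)deca-4,8-dien-1-yl]-2,6,6-trimethyl-2H-pyran-3(6H)-one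
Conditions: AlMe3 (4 equiv), CH2Cl2, −78 to −20 °C
Reagents that add atoms: trimethylaluminium, C[Al](C)C
Why: Lewis-acid-mediated substitution of an anomeric acetate through a cyclic oxocarbenium ion (Kishi-type C-glycosylation with an organoaluminium), in which AlMe3 both ionises C6–OAc and transfers methyl, so both C6 epimers converge on the non-stereogenic gem-dimethyl carbon.

Step 15
Reactants: 27 enone
Product: 29 (2R,5S)-2-[(4Z,8E)-10-Ar-4,8-dimethyl-6-(triethylsilyloxy)deca-4,8-dien-1-yl]-5-hydroxy-2,6,6-trimethyloxan-3-one, via boryl ketone 28 (not isolated)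
Conditions: B2pin2, CuCl (5 mol %), 1-[2-(diphenylphosphino)ferrocenyl]ethyldicyclohexylphosphine (Josiphos, 5 mol %; ligand antipode chosen to give 5S), NaOt-Bu (10 mol %), MeOH (2 equiv), THF, rt; then NaBO3·4H2O, THF/H2O, rt
Reagents that add atoms: sodium perborate, B1(OO1)[O-].[Na+]; bis(pinacolato)diboron (boron present in 28 only), CC1(C)OB(OC1(C)C)B1OC(C)(C)C(C)(C)O1
Why: Copper-catalysed asymmetric conjugate borylation followed by C–B oxidation with retention, in which the chiral bisphosphine–copper boryl should add to the Si face of C5 (the face cis to the C2 side chain) under catalyst control, the substrate bias being small because C2 is remote and C6 carries two identical methyls.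

Step 16
Reactants: 29 hydroxy ketone
Product: 30 (2R,5S)-2-[(4Z,8E)-10-Ar-6-hydroxy-4,8-dimethyldeca-4,8-dien-1-yl]-5-hydroxy-2,6,6-trimethyloxan-3-one
Conditions: PPTS (cat.), MeOH/CH2Cl2, 0 °C
Reagents that add atoms: none
Why: Acid-catalysed methanolysis removes the secondary triethylsilyl ether much faster than the aryl triisopropylsilyl ether, so only C6'–OH is freed.

Step 17
Reactants: 30 diol
Product: 31 (2R,5S)-2-[(4Z,8E)-10-Ar-4,8-dimethyl-6-oxodeca-4,8-dien-1-yl]-5-hydroxy-2,6,6-trimethyloxan-3-one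
Conditions: activated MnO2 (excess), CH2Cl2, rt
Reagents that add atoms: none
Why: MnO2 oxidises only the allylic C6' carbinol and leaves the saturated, hindered C5 carbinol alone, and the neutral heterogeneous conditions should preserve the (Z)-enone geometry and the position of the C8'=C9' alkene.

Step 18
Reactants: 31 silyl-protected enone
Product: 32 (2R,5S)-5-hydroxy-2-[(4Z,8E)-10-(5-hydroxy-2-methoxy-3-methylphenyl)-4,8-dimethyl-6-oxodeca-4,8-dien-1-yl]-2,6,6-trimethyloxan-3-one (target)
Conditions: TBAF, AcOH (1:1), THF, 0 °C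
Reagents that add atoms: none
Why: Fluoride desilylation of the aryl silyl ether, buffered with acetic acid so that the base-sensitive β,γ-unsaturated (Z)-enone and the β-hydroxy ketone are not isomerised or cleaved.

**Compound list**

1 | 4-methoxy-3-methylphenol | COc1ccc(O)cc1C | starting material
2 | triisopropyl(4-methoxy-3-methylphenoxy)silane | COc1ccc(O[Si](C(C)C)(C(C)C)C(C)C)cc1C | intermediate
3 | [2-methoxy-3-methyl-5-(triisopropylsilyloxy)phenyl]lithium | COc1c([Li])cc(O[Si](C(C)C)(C(C)C)C(C)C)cc1C | intermediate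
4 | [2-methoxy-3-methyl-5-(triisopropylsilyloxy)phenyl]methanol | COc1c(CO)cc(O[Si](C(C)C)(C(C)C)C(C)C)cc1C | intermediate
5 | 2-methoxy-3-methyl-5-(triisopropylsilyloxy)benzyl chloride | COc1c(CCl)cc(O[Si](C(C)C)(C(C)C)C(C)C)cc1C | intermediate
6 | but-2-ynal | CC#CC=O | starting material
7 | 3-bromoprop-1-yne (propargyl bromide) | BrCC#C | starting material
8 | allenylzinc bromide | C=C=C[Zn]Br | intermediate
9 | rac-hepta-1,5-diyn-4-ol | CC#CC(O)CC#C | intermediate
10 | (E)-alkenylalane: dimethyl[(1E)-4-(dimethylaluminiooxy)-2-methylhept-1-en-5-yn-1-yl]alane | CC#CC(O[Al](C)C)C/C(C)=C/[Al](C)C | intermediate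
11 | (6E)-8-Ar-6-methyloct-6-en-2-yn-4-ol | COc1c(C)cc(O[Si](C(C)C)(C(C)C)C(C)C)cc1C/C=C(\C)CC(O)C#CC | intermediate
12 | sodium cyclic alkenylalanate (five-membered O–Al–C=C ring, two 2-methoxyethoxy ligands on Al) | COc1c(C)cc(O[Si](C(C)C)(C(C)C)C(C)C)cc1C/C=C(\C)CC1O[Al-](OCCOC)(OCCOC)C(C)=C1.[Na+] | intermediate
13 | (2Z,6E)-8-Ar-2-iodo-6-methylocta-2,6-dien-4-ol | COc1c(C)cc(O[Si](C(C)C)(C(C)C)C(C)C)cc1C/C=C(\C)CC(O)/C=C(/C)I | intermediate
14 | [(2Z,6E)-8-Ar-2-iodo-6-methylocta-2,6-dien-4-yl]oxy(triethyl)silane | COc1c(C)cc(O[Si](C(C)C)(C(C)C)C(C)C)cc1C/C=C(\C)CC(O[Si](CC)(CC)CC)/C=C(/C)I | intermediate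
15 | allylboronic acid pinacol ester | C=CCB1OC(C)(C)C(C)(C)O1 | starting material
16 | 9-[3-(4,4,5,5-tetramethyl-1,3,2-dioxaborolan-2-yl)propyl]-9-borabicyclo[3.3.1]nonane | CC1(C)OB(CCCB2C3CCCC2CCC3)OC1(C)C | intermediate
17 | 2-[(4Z,8E)-10-Ar-4,8-dimethyl-6-(triethylsilyloxy)deca-4,8-dien-1-yl]-4,4,5,5-tetramethyl-1,3,2-dioxaborolane | COc1c(C)cc(O[Si](C(C)C)(C(C)C)C(C)C)cc1C/C=C(\C)CC(O[Si](CC)(CC)CC)/C=C(/C)CCCB1OC(C)(C)C(C)(C)O1 | intermediate
18 | 1-(5-methylfuran-2-yl)ethanone | CC(=O)c1ccc(C)o1 | starting material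
19 | (S)-1-(5-methylfuran-2-yl)ethanol | C[C@H](O)c1ccc(C)o1 | intermediate
20 | (S)-1-(5-methylfuran-2-yl)ethyl N,N-diisopropylcarbamate | C[C@H](OC(=O)N(C(C)C)C(C)C)c1ccc(C)o1 | intermediate
21 | α-lithiated carbamate (Li in place of the carbinol H, retention) | C[C@]([Li])(OC(=O)N(C(C)C)C(C)C)c1ccc(C)o1 | intermediate
22 | lithium boronate (ate) complex of 21 and 17 | [Li+].C[C@]([B-]1(CCC/C(C)=C\C(O[Si](CC)(CC)CC)C/C(C)=C/Cc2cc(O[Si](C(C)C)(C(C)C)C(C)C)cc(C)c2OC)OC(C)(C)C(C)(C)O1)(OC(=O)N(C(C)C)C(C)C)c1ccc(C)o1 | intermediate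
23 | (S)-tertiary boronic ester: 2-[(2S,6Z,10E)-12-Ar-6,10-dimethyl-2-(5-methylfuran-2-yl)-8-(triethylsilyloxy)dodeca-6,10-dien-2-yl]-4,4,5,5-tetramethyl-1,3,2-dioxaborolane | C[C@@](B1OC(C)(C)C(C)(C)O1)(CCC/C(C)=C\C(O[Si](CC)(CC)CC)C/C(C)=C/Cc2cc(O[Si](C(C)C)(C(C)C)C(C)C)cc(C)c2OC)c1ccc(C)o1 | intermediate
24 | (2R,6Z,10E)-12-Ar-6,10-dimethyl-2-(5-methylfuran-2-yl)-8-(triethylsilyloxy)dodeca-6,10-dien-2-ol | COc1c(C)cc(O[Si](C(C)C)(C(C)C)C(C)C)cc1C/C=C(\C)CC(O[Si](CC)(CC)CC)/C=C(/C)CCC[C@@](C)(O)c1ccc(C)o1 | intermediate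
25 | (2R)-2-[(4Z,8E)-10-Ar-4,8-dimethyl-6-(triethylsilyloxy)deca-4,8-dien-1-yl]-6-hydroxy-2,6-dimethyl-2H-pyran-3(6H)-one | COc1c(C)cc(O[Si](C(C)C)(C(C)C)C(C)C)cc1C/C=C(\C)CC(O[Si](CC)(CC)CC)/C=C(/C)CCC[C@@]1(C)OC(C)(O)C=CC1=O | intermediate
26 | (2R)-6-acetoxy-2-[(4Z,8E)-10-Ar-4,8-dimethyl-6-(triethylsilyloxy)deca-4,8-dien-1-yl]-2,6-dimethyl-2H-pyran-3(6H)-one | COc1c(C)cc(O[Si](C(C)C)(C(C)C)C(C)C)cc1C/C=C(\C)CC(O[Si](CC)(CC)CC)/C=C(/C)CCC[C@@]1(C)OC(C)(OC(C)=O)C=CC1=O | intermediate
27 | (2R)-2-[(4Z,8E)-10-Ar-4,8-dimethyl-6-(triethylsilyloxy)deca-4,8-dien-1-yl]-2,6,6-trimethyl-2H-pyran-3(6H)-one | COc1c(C)cc(O[Si](C(C)C)(C(C)C)C(C)C)cc1C/C=C(\C)CC(O[Si](CC)(CC)CC)/C=C(/C)CCC[C@@]1(C)OC(C)(C)C=CC1=O | intermediate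
28 | (2R,5S)-2-[(4Z,8E)-10-Ar-4,8-dimethyl-6-(triethylsilyloxy)deca-4,8-dien-1-yl]-2,6,6-trimethyl-5-(4,4,5,5-tetramethyl-1,3,2-dioxaborolan-2-yl)oxan-3-one | COc1c(C)cc(O[Si](C(C)C)(C(C)C)C(C)C)cc1C/C=C(\C)CC(O[Si](CC)(CC)CC)/C=C(/C)CCC[C@@]1(C)OC(C)(C)[C@@H](B2OC(C)(C)C(C)(C)O2)CC1=O | intermediate
29 | (2R,5S)-2-[(4Z,8E)-10-Ar-4,8-dimethyl-6-(triethylsilyloxy)deca-4,8-dien-1-yl]-5-hydroxy-2,6,6-trimethyloxan-3-one | COc1c(C)cc(O[Si](C(C)C)(C(C)C)C(C)C)cc1C/C=C(\C)CC(O[Si](CC)(CC)CC)/C=C(/C)CCC[C@@]1(C)OC(C)(C)[C@@H](O)CC1=O | intermediate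
30 | (2R,5S)-2-[(4Z,8E)-10-Ar-6-hydroxy-4,8-dimethyldeca-4,8-dien-1-yl]-5-hydroxy-2,6,6-trimethyloxan-3-one | COc1c(C)cc(O[Si](C(C)C)(C(C)C)C(C)C)cc1C/C=C(\C)CC(O)/C=C(/C)CCC[C@@]1(C)OC(C)(C)[C@@H](O)CC1=O | intermediate
31 | (2R,5S)-2-[(4Z,8E)-10-Ar-4,8-dimethyl-6-oxodeca-4,8-dien-1-yl]-5-hydroxy-2,6,6-trimethyloxan-3-one | COc1c(C)cc(O[Si](C(C)C)(C(C)C)C(C)C)cc1C/C=C(\C)CC(=O)/C=C(/C)CCC[C@@]1(C)OC(C)(C)[C@@H](O)CC1=O | intermediate
32 | (2R,5S)-5-hydroxy-2-[(4Z,8E)-10-(5-hydroxy-2-methoxy-3-methylphenyl)-4,8-dimethyl-6-oxodeca-4,8-dien-1-yl]-2,6,6-trimethyloxan-3-one | COc1c(C)cc(O)cc1C/C=C(\C)CC(=O)/C=C(/C)CCC[C@@]1(C)OC(C)(C)[C@@H](O)CC1=O | target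

**Step count.** Total: 18 steps. Longest linear sequence: 15 steps (1, 2, 3, 5, 6, 7, 8, 11, 12, 13, 14, 15, 16, 17, 18).

**Steps most likely to fail, with fallbacks**

Step 11. The furyl-stabilised lithium carbenoid may lose its configuration before it is borylated, or the hindered ate complex may revert to its components instead of rearranging. The fallback makes the same C1'–C2 bond by carbonyl addition. It sets out from boronate 17 and ketone 18. Boronate 17 is oxidised (NaBO3·4H2O, THF/H2O) to the primary alcohol (4Z,8E)-10-Ar-4,8-dimethyl-6-(triethylsilyloxy)deca-4,8-dien-1-ol F1. F1 is converted (I2, PPh3, imidazole, CH2Cl2) to the iodide [(2E,6Z)-1-Ar-10-iodo-3,7-dimethyldeca-2,6-dien-5-yl]oxy(triethyl)silane F2, and F2 gives with magnesium in THF the Grignard reagent [(4Z,8E)-10-Ar-4,8-dimethyl-6-(triethylsilyloxy)deca-4,8-dien-1-yl]magnesium iodide F3. F3 is added to ketone 18 at −78 °C in the presence of a stoichiometric chiral tridentate diamine–phenol ligand (ligand-mediated enantioselective Grignard addition to an aryl methyl ketone). This should give tertiary alcohol 24, where the route is rejoined before step 12.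

Step 14. Methyl transfer may go to the enone carbonyl, or the acetate may fail to ionise because the oxocarbenium ion is conjugated with the electron-poor enone. The fallback changes the order of events so that C6 is methylated on a saturated ring. It sets out from hemiketal 25, which is O-methylated (MeI, Ag2O, CH2Cl2) to the methyl ketal (2R)-2-[(4Z,8E)-10-Ar-4,8-dimethyl-6-(triethylsilyloxy)deca-4,8-dien-1-yl]-6-methoxy-2,6-dimethyl-2H-pyran-3(6H)-one F4. F4 is taken through the conjugate borylation and oxidation of step 15 to the hydroxy ketal (2R,5S)-2-[(4Z,8E)-10-Ar-4,8-dimethyl-6-(triethylsilyloxy)deca-4,8-dien-1-yl]-5-hydroxy-6-methoxy-2,6-dimethyloxan-3-one F5. F5 is then methylated at C6 with AlMe3 and TMSOTf (CH2Cl2, −78 °C) through an ordinary, non-conjugated oxocarbenium ion. This should give 29, where the route is rejoined before step 16.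

Step 15. Facial selectivity at C5 may be poor, or the boryl-copper species may not add at the neopentyl β-carbon. The fallback replaces conjugate borylation by epoxidation and reductive opening, and sets out from enone 27. Weitz–Scheffer epoxidation (t-BuOOH, DBU, CH2Cl2) gives the epoxy ketone (2R)-2-[(4Z,8E)-10-Ar-4,8-dimethyl-6-(triethylsilyloxy)deca-4,8-dien-1-yl]-4,5-epoxy-2,6,6-trimethyloxan-3-one (epoxide oxygen cis to the side chain) F6. Its Cα–O bond is cleaved reductively (PhSeSePh, NaBH4, AcOH, EtOH, 0 °C) to the β-hydroxy ketone 29, where the route is rejoined before step 16. The C5 epimer would be separated by chromatography and returned to 27 by dehydration (MsCl, Et3N).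

Further compounds
F1 | step 11 | (4Z,8E)-10-Ar-4,8-dimethyl-6-(triethylsilyloxy)deca-4,8-dien-1-ol | COc1c(C)cc(O[Si](C(C)C)(C(C)C)C(C)C)cc1C/C=C(\C)CC(O[Si](CC)(CC)CC)/C=C(/C)CCCO
F2 | step 11 | [(2E,6Z)-1-Ar-10-iodo-3,7-dimethyldeca-2,6-dien-5-yl]oxy(triethyl)silane | COc1c(C)cc(O[Si](C(C)C)(C(C)C)C(C)C)cc1C/C=C(\C)CC(O[Si](CC)(CC)CC)/C=C(/C)CCCI
F3 | step 11 | [(4Z,8E)-10-Ar-4,8-dimethyl-6-(triethylsilyloxy)deca-4,8-dien-1-yl]magnesium iodide | COc1c(C)cc(O[Si](C(C)C)(C(C)C)C(C)C)cc1C/C=C(\C)CC(O[Si](CC)(CC)CC)/C=C(/C)CCC[Mg]I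
F4 | step 14 | (2R)-2-[(4Z,8E)-10-Ar-4,8-dimethyl-6-(triethylsilyloxy)deca-4,8-dien-1-yl]-6-methoxy-2,6-dimethyl-2H-pyran-3(6H)-one | COc1c(C)cc(O[Si](C(C)C)(C(C)C)C(C)C)cc1C/C=C(\C)CC(O[Si](CC)(CC)CC)/C=C(/C)CCC[C@@]1(C)OC(C)(OC)C=CC1=O
F5 | step 14 | (2R,5S)-2-[(4Z,8E)-10-Ar-4,8-dimethyl-6-(triethylsilyloxy)deca-4,8-dien-1-yl]-5-hydroxy-6-methoxy-2,6-dimethyloxan-3-one | COc1c(C)cc(O[Si](C(C)C)(C(C)C)C(C)C)cc1C/C=C(\C)CC(O[Si](CC)(CC)CC)/C=C(/C)CCC[C@@]1(C)OC(C)(OC)[C@@H](O)CC1=O
F6 | step 15 | (2R)-2-[(4Z,8E)-10-Ar-4,8-dimethyl-6-(triethylsilyloxy)deca-4,8-dien-1-yl]-4,5-epoxy-2,6,6-trimethyloxan-3-one, epoxide oxygen cis to the side chain | COc1c(C)cc(O[Si](C(C)C)(C(C)C)C(C)C)cc1C/C=C(\C)CC(O[Si](CC)(CC)CC)/C=C(/C)CCC[C@@]1(C)OC(C)(C)[C@H]2O[C@H]2C1=O
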